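The six-membered ring is disconnected across C1–C2 and C5–C6. What makes this possible is the 1,4-relationship of the quaternary carbinol carbon C1 and the oxygen-bearing C4 across the C2=C3 double bond of the single carbocycle, the signature of a 4-formyl-4-alkylcyclohex-2-enone. A catalytic enantioselective [4+2] cycloaddition of a 1-amino-3-siloxybutadiene to an α-alkylacrolein closes that ring, fixes C1 with the C17 chain in place and, after acid treatment, leaves the enone, all in one operation. The formyl group is later exchanged for hydroxyl, and the enone is used to oxygenate C5 and C4. The dienophile is a 2-methylidene C19 aldehyde with a remote E alkene.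

Key step: step 8

Ring locants in the text: C1 quaternary carbinol carbon, C2=C3 alkene, C4 and C5 secondary carbinol carbons, C6 methylene; systematic names carry their own locants.

Assumption: the (1R,2R) antipode of the chromium salen catalyst is taken to give the 1R centre; if the sense of induction proves opposite, the (1S,2S) antipode is used and nothing else changes.

Step 1
Reactants: 1 (E)-hexadec-11-en-1-ol
Product: 2 (E)-1-bromohexadec-11-ene
Conditions: CBr4, PPh3, CH2Cl2, 0 °C
Reagents that add atoms: tetrabromomethane, BrC(Br)(Br)Br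
Why: Appel bromination replaces the primary hydroxyl by SN2 attack of bromide on the alkoxyphosphonium ion under neutral conditions that leave the E alkene untouched.

Step 2
Reactants: 2 (E)-1-bromohexadec-11-ene; 3 oxetane
Product: 5 (E)-nonadec-14-en-1-ol, via (E)-hexadec-11-enylmagnesium bromide 4 (not isolated)
Conditions: Mg, THF, reflux; then 3, CuI (10 mol%), THF, 0 °C → reflux; 1 M HCl
Reagents that add atoms: none
Why: copper-catalysed ring opening of the strained four-membered ether by a primary alkyl Grignard reagent is a dependable three-carbon homologation to the primary alcohol.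

Step 3
Reactants: 5 (E)-nonadec-14-en-1-ol
Product: 6 (E)-nonadec-14-enal
Conditions: TEMPO (10 mol%), PhI(OAc)2, CH2Cl2, rt
Reagents that add atoms: none
Why: oxoammonium-catalysed oxidation stops at the aldehyde and does not touch an isolated alkene.

Step 4
Reactants: 6 (E)-nonadec-14-enal
Product: 7 (E)-2-methylidenenonadec-14-enal
Conditions: 37% aq. CH2O, pyrrolidine (10 mol%), EtCO2H (10 mol%), i-PrOH, 45 °C
Reagents that add atoms: formaldehyde, C=O
Why: amine-catalysed Mannich condensation with formaldehyde followed by loss of the amine (organocatalytic α-methylenation) converts a linear aldehyde into the 2-substituted acrolein without moving the remote alkene.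

Step 5
Reactants: 8 (E)-4-methoxybut-3-en-2-one; 9 benzylamine
Product: 10 (Z)-4-(benzylamino)but-3-en-2-one
Conditions: CH2Cl2, rt
Reagents that add atoms: none
Why: conjugate addition–elimination of the amine on the β-methoxy enone (vinylogous transamidation) gives the hydrogen-bonded Z enaminone.

Step 6
Reactants: 10 (Z)-4-(benzylamino)but-3-en-2-one
Product: 11 methyl N-benzyl-N-[(1E)-3-oxobut-1-en-1-yl]carbamate
Conditions: NaN(SiMe3)2, THF, −78 °C; ClCO2Me, −78 → 0 °C
Reagents that add atoms: methyl chloroformate, COC(=O)Cl
Why: N-acylation of the enaminone anion gives the vinylogous imide, which relaxes to the E geometry once the internal N–H···O hydrogen bond is gone.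

Step 7
Reactants: 11 methyl N-benzyl-N-[(1E)-3-oxobut-1-en-1-yl]carbamate
Product: 12 methyl N-benzyl-N-[(1E)-3-(tert-butyldimethylsilyloxy)buta-1,3-dien-1-yl]carbamate
Conditions: KN(SiMe3)2, THF, −78 °C; t-BuMe2SiCl, −78 °C → rt
Reagents that add atoms: tert-butyldimethylsilyl chloride, CC(C)(C)[Si](C)(C)Cl
Why: kinetic deprotonation of the methyl ketone and O-silylation of the cross-conjugated enolate give the 1-amino-3-siloxy diene.

Step 8
Reactants: 7 (E)-2-methylidenenonadec-14-enal; 12 methyl N-benzyl-N-[(1E)-3-(tert-butyldimethylsilyloxy)buta-1,3-dien-1-yl]carbamate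
Product: 14 (1R)-1-[(E)-heptadec-12-enyl]-4-oxocyclohex-2-ene-1-carbaldehyde, via endo cycloadduct 13 (not isolated)
Conditions: (1R,2R)-(salen)CrSbF6 (5 mol%; trivalent chromium; salen = N,N'-bis(3,5-di-tert-butylsalicylidene)cyclohexane-1,2-diaminate), 4 Å MS, CH2Cl2, −40 °C; then 48% aq. HF, MeCN, 0 °C → rt
Reagents that add atoms: none
Why: Coordination of the enal oxygen to the cationic chromium centre lowers the LUMO of 7, and the diene engages it in a concerted cycloaddition in which bonding is advanced at C5–C6 (diene CH2 terminus to the enal β-carbon) and lags at C1–C2 (nitrogen-bearing terminus to the enal α-carbon). The closest known reaction type is the chromium salen-catalysed enantioselective Diels–Alder reaction of N-acyl-1-amino-3-siloxybutadienes with α-alkylacroleins such as 2-ethylacrolein. The six-membered carbocycle is closed by intermolecular [4+2] cycloaddition, both ring bonds being formed in that event. The quaternary centre C1 is set by the chiral salen ligand, which leaves one enantiotopic face of the bound enal open, while the endo-placed formyl group defines a transient C2 centre that is erased afterwards. The step needs head-to-tail regioselectivity, secured by the matched 1-amino-3-siloxy polarisation of the diene, and enantiofacial selectivity, secured by the catalyst together with the carbamate nitrogen, which neither binds chromium nor permits an uncatalysed background reaction at −40 °C. Aqueous HF then cleaves the silyl enol ether and expels methyl N-benzylcarbamate by β-elimination, which should leave the C2=C3 alkene conjugated to the C4 ketone with the non-enolisable formyl group intact.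

Step 9
Reactants: 14 (1R)-1-[(E)-heptadec-12-enyl]-4-oxocyclohex-2-ene-1-carbaldehyde
Product: 16 (4R)-4-[(E)-heptadec-12-enyl]-4-hydroxycyclohex-2-en-1-one, via tertiary formate 15 (not isolated)
Conditions: Me3SiOOSiMe3, SnCl4 (20 mol%), 4 Å MS, CH2Cl2, −40 → 0 °C; Me2S quench; then K2CO3 (cat.), MeOH, 0 °C
Reagents that add atoms: bis(trimethylsilyl) peroxide, C[Si](C)(C)OO[Si](C)(C)C
Why: Proposed new method: the Lewis acid should activate the hindered formyl group toward addition of the silyl peroxide, and in the resulting silylperoxy hemiacetal the tertiary ring carbon should migrate to oxygen with retention in preference to hydride, while the non-electrophilic silyl peroxide spares both alkenes and the electron-poor enone resists ionisation of the tertiary formate; the closest known reactions are the Baeyer–Villiger oxidation of ketones bearing isolated alkenes with Me3SiOOSiMe3 and SnCl4 or Me3SiOSO2CF3 and the peracid oxidation of α-quaternary aldehydes to formates, and the formate is then removed by mild transesterification.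

Step 10
Reactants: 16 (4R)-4-[(E)-heptadec-12-enyl]-4-hydroxycyclohex-2-en-1-one
Product: 17 (4R)-4-[(E)-heptadec-12-enyl]-4-(triethylsilyloxy)cyclohex-2-en-1-one
Conditions: Et3SiOSO2CF3, 2,6-lutidine, CH2Cl2, −78 → 0 °C
Reagents that add atoms: triethylsilyl trifluoromethanesulfonate, CC[Si](CC)(CC)OS(=O)(=O)C(F)(F)F
Why: a silyl triflate with a hindered pyridine base silylates tertiary alcohols quickly at low temperature without enolising the enone.

Step 11
Reactants: 17 (4R)-4-[(E)-heptadec-12-enyl]-4-(triethylsilyloxy)cyclohex-2-en-1-one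
Product: 18 (4R,6R)-4-[(E)-heptadec-12-enyl]-6-hydroxy-4-(triethylsilyloxy)cyclohex-2-en-1-one
Conditions: KN(SiMe3)2, THF, −78 °C; 2-(phenylsulfonyl)-3-phenyloxaziridine, −78 °C; AcOH quench
Reagents that add atoms: 2-(phenylsulfonyl)-3-phenyloxaziridine, O=S(=O)(N1OC1c1ccccc1)c1ccccc1
Why: C5 is the only enolisable position because C1 is quaternary, and the potassium enolate should be hydroxylated by the N-sulfonyloxaziridine (enolate oxidation of the Davis type) on the face anti to the pseudoaxial silyloxy group at C1, the chain lying pseudoequatorial, so that the C5 hydroxyl is placed trans to the C1 oxygen.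

Step 12
Reactants: 18 (4R,6R)-4-[(E)-heptadec-12-enyl]-6-hydroxy-4-(triethylsilyloxy)cyclohex-2-en-1-one
Product: 19 (1R,2R,5R)-5-[(E)-heptadec-12-enyl]-5-(triethylsilyloxy)cyclohex-3-ene-1,2-diol
Conditions: Me4NBH(OAc)3, MeCN/AcOH, −30 °C
Reagents that add atoms: none
Why: in this hydroxyl-directed reduction of the Evans–Saksena type the C5 hydroxyl exchanges onto boron and delivers hydride to its own face of the C4 carbonyl, a path reinforced by the preference for an equatorial allylic alcohol, which should give the trans-4,5-diol by clean 1,2-reduction and place the C4 hydroxyl cis to the C1 oxygen.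

Step 13
Reactants: 19 (1R,2R,5R)-5-[(E)-heptadec-12-enyl]-5-(triethylsilyloxy)cyclohex-3-ene-1,2-diol
Product: 20 (1R,2R,4R)-4-[(E)-heptadec-12-enyl]cyclohex-5-ene-1,2,4-triol
Conditions: Bu4NF, AcOH, THF, 0 °C → rt
Reagents that add atoms: none
Why: fluoride-mediated cleavage of the Si–O bond under acetic acid buffering frees the tertiary allylic alcohol without ionising it or disturbing any stereocentre.

Compound list
1 | (E)-hexadec-11-en-1-ol | CCCC/C=C/CCCCCCCCCCO | starting material
2 | (E)-1-bromohexadec-11-ene | CCCC/C=C/CCCCCCCCCCBr | intermediate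
3 | oxetane | C1COC1 | starting material
4 | (E)-hexadec-11-enylmagnesium bromide | CCCC/C=C/CCCCCCCCCC[Mg]Br | intermediate
5 | (E)-nonadec-14-en-1-ol | CCCC/C=C/CCCCCCCCCCCCCO | intermediate
6 | (E)-nonadec-14-enal | CCCC/C=C/CCCCCCCCCCCCC=O | intermediate
7 | (E)-2-methylidenenonadec-14-enal | CCCC/C=C/CCCCCCCCCCCC(=C)C=O | intermediate
8 | (E)-4-methoxybut-3-en-2-one | CO/C=C/C(C)=O | starting material
9 | benzylamine | NCc1ccccc1 | starting material
10 | (Z)-4-(benzylamino)but-3-en-2-one | CC(=O)/C=C\NCc1ccccc1 | intermediate
11 | methyl N-benzyl-N-[(1E)-3-oxobut-1-en-1-yl]carbamate | COC(=O)N(Cc1ccccc1)/C=C/C(C)=O | intermediate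
12 | methyl N-benzyl-N-[(1E)-3-(tert-butyldimethylsilyloxy)buta-1,3-dien-1-yl]carbamate | COC(=O)N(Cc1ccccc1)/C=C/C(=C)O[Si](C)(C)C(C)(C)C | intermediate
13 | methyl N-benzyl-N-[(1S,6R)-3-(tert-butyldimethylsilyloxy)-6-formyl-6-[(E)-heptadec-12-enyl]cyclohex-2-en-1-yl]carbamate (endo adduct, formyl cis to nitrogen) | CCCC/C=C/CCCCCCCCCCC[C@]1(C=O)[C@@H](N(Cc2ccccc2)C(=O)OC)C=C(O[Si](C)(C)C(C)(C)C)CC1 | intermediate
14 | (1R)-1-[(E)-heptadec-12-enyl]-4-oxocyclohex-2-ene-1-carbaldehyde | CCCC/C=C/CCCCCCCCCCC[C@]1(C=O)C=CC(=O)CC1 | intermediate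
15 | (1R)-1-[(E)-heptadec-12-enyl]-4-oxocyclohex-2-en-1-yl formate | CCCC/C=C/CCCCCCCCCCC[C@]1(OC=O)C=CC(=O)CC1 | intermediate
16 | (4R)-4-[(E)-heptadec-12-enyl]-4-hydroxycyclohex-2-en-1-one | CCCC/C=C/CCCCCCCCCCC[C@]1(O)C=CC(=O)CC1 | intermediate
17 | (4R)-4-[(E)-heptadec-12-enyl]-4-(triethylsilyloxy)cyclohex-2-en-1-one | CCCC/C=C/CCCCCCCCCCC[C@]1(O[Si](CC)(CC)CC)C=CC(=O)CC1 | intermediate
18 | (4R,6R)-4-[(E)-heptadec-12-enyl]-6-hydroxy-4-(triethylsilyloxy)cyclohex-2-en-1-one | CCCC/C=C/CCCCCCCCCCC[C@]1(O[Si](CC)(CC)CC)C=CC(=O)[C@H](O)C1 | intermediate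
19 | (1R,2R,5R)-5-[(E)-heptadec-12-enyl]-5-(triethylsilyloxy)cyclohex-3-ene-1,2-diol | CCCC/C=C/CCCCCCCCCCC[C@]1(O[Si](CC)(CC)CC)C=C[C@@H](O)[C@H](O)C1 | intermediate
20 | (1R,2R,4R)-4-[(E)-heptadec-12-enyl]cyclohex-5-ene-1,2,4-triol | CCCC/C=C/CCCCCCCCCCC[C@]1(O)C=C[C@@H](O)[C@H](O)C1 | target

Total step count: 13. Longest linear sequence: 10 steps (steps 1–4 and 8–13); steps 5–7 are a three-step branch to the diene.

Steps most likely to fail

Step 9. In the silylperoxy hemiacetal, hydride migration (leading to the carboxylic acid) or peroxide oligomerisation at the aldehyde may outrun migration of the ring carbon, whose migratory aptitude is lowered by the neighbouring enone. The fallback sets out from 14 and returns at 16, using known reactions only. MeTi(OiPr)3 in THF at −30 °C should add to the formyl group in preference to the enone and give (4R)-4-[(E)-heptadec-12-enyl]-4-(1-hydroxyethyl)cyclohex-2-en-1-one F1 as a mixture of carbinol epimers. Dess–Martin oxidation should then give the methyl ketone (4R)-4-acetyl-4-[(E)-heptadec-12-enyl]cyclohex-2-en-1-one F2. Baeyer–Villiger oxidation of this ketone with Me3SiOOSiMe3 and catalytic Me3SiOSO2CF3 in CH2Cl2 (−78 → −20 °C), a reagent pair established for ketones that carry isolated alkenes, should insert oxygen on the side of the tertiary ring carbon with retention. The product, (1R)-1-[(E)-heptadec-12-enyl]-4-oxocyclohex-2-en-1-yl acetate F3, is methanolysed with K2CO3 in MeOH to give 16.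

Step 11. Both faces of C5 are flanked by a C1 substituent, so facial discrimination at the enolate may be poor or may favour entry of oxygen syn to the silyloxy group. The fallback sets out from 17 and returns at 18, replacing facial control by SN2 inversion. The same enolate oxidation would then deliver mainly the C5 epimer (4R,6S)-4-[(E)-heptadec-12-enyl]-6-hydroxy-4-(triethylsilyloxy)cyclohex-2-en-1-one F4. Mitsunobu esterification of this α-hydroxy ketone with 4-nitrobenzoic acid, PPh3 and diisopropyl azodicarboxylate in toluene at 0 °C should invert C5 and give (1R,5R)-5-[(E)-heptadec-12-enyl]-2-oxo-5-(triethylsilyloxy)cyclohex-3-en-1-yl 4-nitrobenzoate F5. Brief methanolysis with K2CO3 in MeOH at 0 °C then gives 18.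

Step 8. The long-chain enal may be bound or shielded less well than short α-alkylacroleins, which would erode enantiofacial control, and acid-promoted loss of the carbamate next to the free aldehyde may be sluggish. The fallback sets out from 7 and returns at 14, changing the mode of activation from Lewis-acid to hydrogen-bond catalysis and using a more reactive diene. The commercial diene (E)-3-(tert-butyldimethylsilyloxy)-N,N-dimethylbuta-1,3-dien-1-amine F6 is combined with 7 in toluene at −78 °C in the presence of the enantiomer of 2,2-dimethyl-α,α,α',α'-tetra(naphthalen-1-yl)-1,3-dioxolane-4,5-dimethanol (20 mol%) that favours the 1R centre. The diol activates the enal by hydrogen bonding to its carbonyl oxygen, and the cycloaddition should give the amino adduct (1R,2S)-4-(tert-butyldimethylsilyloxy)-2-(dimethylamino)-1-[(E)-heptadec-12-enyl]cyclohex-3-ene-1-carbaldehyde F7. Treatment of the crude adduct with aqueous HF in MeCN hydrolyses the silyl enol ether and expels the protonated amine readily to give 14.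

Further compounds
F1 | step 9 | (4R)-4-[(E)-heptadec-12-enyl]-4-(1-hydroxyethyl)cyclohex-2-en-1-one (carbinol epimers) | CCCC/C=C/CCCCCCCCCCC[C@]1(C(C)O)C=CC(=O)CC1
F2 | step 9 | (4R)-4-acetyl-4-[(E)-heptadec-12-enyl]cyclohex-2-en-1-one | CCCC/C=C/CCCCCCCCCCC[C@]1(C(C)=O)C=CC(=O)CC1
F3 | step 9 | (1R)-1-[(E)-heptadec-12-enyl]-4-oxocyclohex-2-en-1-yl acetate | CCCC/C=C/CCCCCCCCCCC[C@]1(OC(C)=O)C=CC(=O)CC1
F4 | step 11 | (4R,6S)-4-[(E)-heptadec-12-enyl]-6-hydroxy-4-(triethylsilyloxy)cyclohex-2-en-1-one | CCCC/C=C/CCCCCCCCCCC[C@]1(O[Si](CC)(CC)CC)C=CC(=O)[C@@H](O)C1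
F5 | step 11 | (1R,5R)-5-[(E)-heptadec-12-enyl]-2-oxo-5-(triethylsilyloxy)cyclohex-3-en-1-yl 4-nitrobenzoate | CCCC/C=C/CCCCCCCCCCC[C@]1(O[Si](CC)(CC)CC)C=CC(=O)[C@H](OC(=O)c2ccc(cc2)[N+](=O)[O-])C1
F6 | step 8 | (E)-3-(tert-butyldimethylsilyloxy)-N,N-dimethylbuta-1,3-dien-1-amine | CN(C)/C=C/C(=C)O[Si](C)(C)C(C)(C)C
F7 | step 8 | (1R,2S)-4-(tert-butyldimethylsilyloxy)-2-(dimethylamino)-1-[(E)-heptadec-12-enyl]cyclohex-3-ene-1-carbaldehyde | CCCC/C=C/CCCCCCCCCCC[C@]1(C=O)[C@@H](N(C)C)C=C(O[Si](C)(C)C(C)(C)C)CC1
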